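(The numbers are made up; the rest is arithmetic.)

I had the same amounts of substrate and catalyst to spend in each set-up, and what I had to decide for the next run was how fast the substrate should reach the catalyst.

common to all: free catalyst 1.0 mM

| charge | substrate | time | remark |
|---|---|---|---|
| spring | 0.10 M | 4.0 min | a closed flask charged with all of it at once and left for 4.0 min |
| winter | 0.10 M |  | a single well-mixed tank run continuously and read at steady state, 4.0 min in it on average |
| noon | 0.10 M (fed, over 3.20 min) | 4.0 min | all but substrate at the start; substrate goes in evenly over 3.20 min, the run ends at 4.0 min |

    2 substrate → homo dimer (k1 = 0.084 L mol⁻¹ s⁻¹)
    catalyst intermediate → free catalyst + product (k2 = 0.98 s⁻¹)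
    substrate + free catalyst → catalyst intermediate (k3 = 56 L mol⁻¹ s⁻¹)

1. the set-up with the highest amount of product at the outlet or at the end, in percent of the substrate put in ("none" if the first two lie within 2 percentage points) (spring / winter / noon / none)
2. amount of product at the outlet or at the end, in percent of the substrate put in, spring
3. amount of product at the outlet or at the end, in percent of the substrate put in, winter
4. amount of product at the outlet or at the end, in percent of the substrate put in, noon

- percentages count the substrate that a species holds: one homo dimer counts as two
- a doubled species enters its step squared and goes two at a time
- the stated concentrations are those of everything mixed, before any reaction; amounts are the same in each set-up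
- the feed brings no volume worth counting
- run time (spring): 4.0 min

I counted turnovers. Product leaves the catalyst intermediate with the rate constant 0.98 s⁻¹, the top turnover frequency, so if the whole charge of 1.0 mM sat as catalyst intermediate it would turn substrate at a top rate of 0.980 mM s⁻¹. I took the time τ over which the substrate arrives and divided the charge by τ and by that top rate. For noon this load L, the share of the catalyst that must sit as catalyst intermediate for turnover to keep pace with the feed, is 0.531. Holding that share takes a substrate level of the ratio of the release and binding constants times L/(1−L), which I reckoned at 0.0199 M.

At that level, I reckoned the dimer step would take 12.7% of the substrate during the feed. The 0.800 min after the feed offered 0.0470 M of turnover at the top rate, more than the reckoned level.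

Spring looked worse, because at its start the dimer step uses 1.68 mM s⁻¹ of substrate, faster than the top rate. For winter, with 4.0 min on average as τ, the load is 0.425 and the level 0.0129 M. By my reckoning 12.9% of the substrate would leave unconverted and 6.76% would go to homo dimer, together more than the homo dimer share I had reckoned for noon. I settled on dosing, as in noon.

The forecast also named noon, with 65% for spring, 85.6% for winter and 90% for noon, saying that feeding “keeps dimer to about 7%”, where I had reckoned 12.7%.

Noon gave 91.1% of product, against 65.5% in spring and 85.5% in winter. At 2.00 min in noon, during the feed, catalyst intermediate held 46.7% of the catalyst, beside my load of 53.1%. In the neighbour of noon charged with 4.0 × 10⁻⁴ M of free catalyst, the load comes to 1.33, above one. That neighbour ended at 4.00 min with 52.5% of product, and the substrate still unbound stood at 18.8%.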